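The data stem from a simulated flask with made-up constants, and the scatter is random.

The intermediate goes either to the other capture product or to the target, so the comparison to make is between the two capture rates.

common to all: gas 43 mM (held)
- maple: substrate 0.54 M; second nucleophile 1.5 equiv; run made earlier
- elm: substrate 1.2 M; second nucleophile 1.5 equiv; run made earlier
- alder: substrate 0.80 M; second nucleophile 0.75 equiv; run made earlier
- flask: substrate 0.80 M; second nucleophile 1.50 equiv; time 15 d

- maple (time / d: other capture product / %, target / %): 2.50: 38, 46; 5.00: 41, 50; 8.00: 45, 58; 10.0: 46, 53; 12.0: 48, 54; 15.0: 45, 55
- elm (time / d: other capture product / %, target / %): 1.25: 38, 15; 2.08: 47, 27; 3.00: 55, 34; 5.00: 61, 33; 10.0: 68, 38; 15.0: 68, 39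
- alder (time / d: other capture product / %, target / %): 1.25: 19, 33; 4.00: 31, 55; 8.00: 37, 65; 10.0: 37, 67; 15.0: 34, 64

(standard deviation of a reading: 2 percentage points)

* ratio of other capture product to target at 1.0 h
* ratio of other capture product to target at 15 d
* which of other capture product and target there is more of at 15 d

- at the start none of first nucleophile is dissolved
- the numbers in the tables scatter with a standard deviation of 2 percentage points
- reactions considered so far: second nucleophile + intermediate -> other capture product; substrate -> intermediate; gas <-> first nucleophile; first nucleophile + intermediate -> target

With the gas held at 43 mM in maple, elm and alder, the ratio of those rates should be a constant times [second nucleophile] once [first nucleophile] stands steady. Each run's last reading gives that constant, a selectivity factor, as the final ratio of other capture product to target over the mean [second nucleophile], taken as the charge less half the other capture product. Maple reads 1.19 L mol⁻¹, elm 1.25 L mol⁻¹ and alder 1.14 L mol⁻¹, with a mean of 1.20 L mol⁻¹.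

For the flask, the charge gives 1.43. A first subtraction gives 1.15 and a second gives 1.18. This is the capture number, the other capture product formed per target over the whole run. It stands above one, so the reckoning here puts the other capture product ahead in the flask.

At the start none of first nucleophile is dissolved, so one number may not hold early. The elm reading at 1.25 d is 2.53, above the 1.88 the number gives there, though that ratio of two readings carries their scatter of 2 percentage points each. For 1.0 h the reckoning here therefore offers 1.43 as a lower mark.

The forecast gives 6 at 1.0 h, 1.25 at 15 d and other capture product in the lead, holding that “The lag is unresolved but short”. Its value at 15 d stands above the capture number.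

The flask gives 2.10 at 1.0 h and 1.21 at 15 d, with other capture product ahead.

    second nucleophile + intermediate → other capture product (k = 7.20 × 10⁻⁴ L mol⁻¹ s⁻¹)
    substrate → intermediate (k = 7.30 × 10⁻⁶ s⁻¹)
    gas ⇌ first nucleophile, rate k3*(csat - [first nucleophile]) (kL = 7.10 × 10⁻⁴ s⁻¹)
    first nucleophile + intermediate → target (k = 0.0140 L mol⁻¹ s⁻¹)

The capture number of 1.18 stands beside that 1.21, while the forecast and the flask part at 1.0 h, where the flask's value lies above the lower mark. A neighbouring flask holds 0.380 equiv of second nucleophile. Its charge gives 0.363, the subtractions give 0.236 and then a capture number of 0.272, below one, which puts the target ahead. That neighbouring flask ends at a ratio of 0.269, with 78.8% target and 21.2% other capture product.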